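In Tuesday's run substrate slows down faster than a single rate constant allows, so the hunch of plain first-order decay has to go before any quick number is given.

common to all: substrate 0.010 M

|  | capture agent | remark | time |
|---|---|---|---|
| Tuesday's | 1 mM | the very flask that is asked about, followed so far |  |
| flask | 1.00 mM |  | 12 d |

Tuesday's run (percent of the substrate charged)

| time / d | intermediate A / % | target / % | substrate / % |
|---|---|---|---|
| 0.0556 | 8.7 | 10.1 | 47.4 |
| 0.208 | 13.4 | 21.3 | 13.1 |
| 0.625 | 8.3 | 26.2 | 1.1 |
| 2.08 | 1.5 | 27.2 | 0 |
| 6.00 | 0 | 26.7 | 0.1 |

(scatter of a reading: 0.5 percentage points)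

1. time up to 12 d at which intermediate A stands highest
2. the amount of intermediate A, in percent of the substrate charged, at that time
3. the first time at which intermediate A reaches 6.9%, in the same percent

- what was read earlier has a scatter of 0.5 percentage points, one standard deviation

1. In Tuesday's run, the apparent first-order constant of substrate is 13.4 d⁻¹ up to the first reading and 5.94 d⁻¹ from the second to the third, a clear drop.
2. Each stretch of curve is replaced by its mean, 73.7% and 7.10% of the charge, and the constant is split into a first-order part and a part proportional to substrate. Break-even concentration, where the two parts are equal: 0.00458 M. This is a rough reading, since 1.1% carries a scatter of 0.5 percentage points. Logarithmic means, as a check on the averaging, give 0.00472 M.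
3. Integrating this rate law, the share of charged substrate leaving by first-order routes is (c*/c) ln(1 + c/c*), for starting concentration c and break-even c*. For Tuesday's run that is 53.0%, so the target reading of 27.2% is 51.3% of that share.
4. The highest reading of intermediate A in Tuesday's run, 13.4% at 0.208 d, stands above its neighbours, and 0% is read at 6.00 d; that reading is the estimate of the peak.
5. A straight line to the first reading of intermediate A reaches 6.9% at 1.06 h. Substrate falls to 47.4% over that stretch, so the expected crossing is somewhat earlier.

The forecast (“I read its curve directly rather than scaling anything”) gives 13.6% at 0.2 d and the level at 0.9 h.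

The flask gives 13.8% at 0.203 d, and reaches the level at 0.918 h, earlier than the straight line. At 0.203 d, substrate in the flask stands at 14.2% of its charge, or 0.00142 M, under the break-even 0.00458 M read from Tuesday's run. The first-order share reckoned above leaves 47.0% for the other route, and self-condensation product in the flask holds 47.8% at 12.0 d, with both its substrates counted.

    intermediate B → decomposed reagent (k = 1.20 × 10⁻⁵ s⁻¹)
    capture agent + intermediate C → trapped intermediate (k = 9.20 × 10⁻⁴ M⁻¹ s⁻¹)
    intermediate A ⇌ intermediate C (K = 1.20, k = 1.10 × 10⁻⁵ s⁻¹)
    substrate → intermediate A (k = 2.90 × 10⁻⁵ s⁻¹)
    intermediate A → intermediate B (k = 2.00 × 10⁻⁵ s⁻¹)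
    2 substrate → self-condensation product (k = 0.00680 M⁻¹ s⁻¹)
    intermediate B → side product (k = 5.40 × 10⁻⁵ s⁻¹)
    substrate → target (k = 3.10 × 10⁻⁵ s⁻¹)

In a neighbour flask with 0.025 M of substrate, the break-even gives a first-order share of 34.2% and, taking the same 51.3% of that share, target of 17.5%. That neighbour flask ends with 17.3% of target.

The earlier runs and the new flask stem from a simulated flask with made-up constants, and the scatter is random.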